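**Retrosynthetic overview**
1. Numbering used throughout: ring C1 (carries the side chain), C2 (CH2), C3 (CHCl), C4 (C(CH3)OH), C5 (CH–O-angeloyl), C6 (CH–OAc); side chain C7(=C7'H2)–C8(O-angeloyl)–C9H2–C10(OH)–C11(CH3)2OH.
2. Side chain, made last: C10/C11 diol by ligand-controlled osmylation of a prenyl-type alkene (cross-metathesis of a C8 allyl carbinol); both angelates in one double acylation; C8 by catalytic allylboration of a 2-substituted acrolein obtained by α-methylenation of a C1 acetaldehyde arm.
3. Ring adjustment: axial C6–OH by bulky-hydride reduction of a C6 ketone that comes from hydroboration of a C1=C6 alkene; C4–OH by Baeyer–Villiger excision of a formyl group.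
4. Key disconnection: the cyclohexane, the only ring (formed in step 6), is cut across C2–C3 and C5–C4 into the diene C2=C1–C6=C5 (1-silyloxy, 3-alkyl) and the dienophile C3=C4, (E)-3-chloro-2-methylacrolein, joined by a catalytic enantioselective Diels–Alder reaction.
5. Enabling feature: the ring edge C3(Cl)–C4(CH3)(O) is a masked (E)-β-chloro-α-methyl enal (Cl trans to O = E geometry; the tertiary O is the former CHO). The C5 oxygen and the C1 branch sit at positions 1 and 3 of the diene C2–C1–C6–C5, so both polarise it toward C2, and the cis C4–O/C5–O pair is the endo outcome.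

Key step: step 6

Assumption: the face selectivity of the oxazaborolidinium catalyst (step 6), the chiral phosphoric acid (step 15) and the cinchona ligand (step 19) is taken from the accepted models; each exists in both mirror-image (or pseudo-enantiomeric) forms, so an inverted sense would be met with the antipode without change of route.

**Route**

Step 1
Reactants: 1 4-(tert-butyldimethylsilyloxy)but-1-yne
Product: 3 (E)-5-(tert-butyldimethylsilyloxy)-3-methylpent-2-en-1-ol, via alkenylalane 2 (not isolated)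
Conditions: Me3Al, Cp2ZrCl2 (0.25 equiv), CH2Cl2, 0 °C to rt; then n-BuLi, (CH2O)n, THF, −78 °C to rt; aq. NH4Cl/Rochelle salt
Reagents that add atoms: trimethylaluminium, C[Al](C)C; paraformaldehyde (as formaldehyde), C=O
Why: Negishi zirconium-catalysed carboalumination adds CH3 and Al syn across the terminal alkyne (Al on the terminal carbon), and the alanate formed with n-BuLi is hydroxymethylated with retention, so the trisubstituted alkene should be E.

Step 2
Reactants: 3 (E)-5-(tert-butyldimethylsilyloxy)-3-methylpent-2-en-1-ol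
Product: 4 (E)-5-(tert-butyldimethylsilyloxy)-3-methylpent-2-enal
Conditions: MnO2, CH2Cl2, rt
Reagents that add atoms: none
Why: MnO2 allylic oxidation should stop at the enal and leave the silyl ether and the alkene geometry untouched.

Step 3
Reactants: 4 (E)-5-(tert-butyldimethylsilyloxy)-3-methylpent-2-enal
Product: 5 (E)-1-(tert-butyldimethylsilyloxy)-3-[2-(tert-butyldimethylsilyloxy)ethyl]buta-1,3-diene
Conditions: TBSOTf, Et3N, Et2O, 0 °C
Reagents that add atoms: tert-butyldimethylsilyl triflate, CC(C)(C)[Si](C)(C)OS(=O)(=O)C(F)(F)F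
Why: Soft enolisation (O-silylation to the silyloxocarbenium ion, then γ-deprotonation by the amine at the unhindered C-methyl group of the s-trans cation) is the standard route from 3-methyl-2-enals to (E)-1-silyloxy-1,3-dienes and should favour the 2-substituted diene over the internal isomer.

Step 4
Reactants: 6 prop-2-yn-1-ol
Product: 8 (E)-3-chloro-2-methylprop-2-en-1-ol, via alkenylalane 7 (not isolated)
Conditions: Me3Al (3 equiv), Cp2ZrCl2 (0.25 equiv), CH2Cl2, 0 °C to rt; then N-chlorosuccinimide, THF, −30 to 0 °C; aq. Rochelle salt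
Reagents that add atoms: trimethylaluminium, C[Al](C)C; N-chlorosuccinimide, O=C1CCC(=O)N1Cl
Why: The same syn-carboalumination on the aluminium alkoxide of propargyl alcohol, followed by chlorinolysis of the alkenyl–Al bond with retention, should fix Cl cis to CH3 (E).

Step 5
Reactants: 8 (E)-3-chloro-2-methylprop-2-en-1-ol
Product: 9 (E)-3-chloro-2-methylprop-2-enal
Conditions: MnO2, CH2Cl2, rt (used as a solution)
Reagents that add atoms: none
Why: MnO2 allylic oxidation should give the volatile enal with its E geometry intact.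

Step 6
Reactants: 5 (E)-1-(tert-butyldimethylsilyloxy)-3-[2-(tert-butyldimethylsilyloxy)ethyl]buta-1,3-diene; 9 (E)-3-chloro-2-methylprop-2-enal
Product: 10 (1S,2R,6R)-2-(tert-butyldimethylsilyloxy)-4-[2-(tert-butyldimethylsilyloxy)ethyl]-6-chloro-1-methylcyclohex-3-ene-1-carbaldehyde (target numbering: C1=C6 alkene, 3R,4S,5R; OTBS cis to CHO, Cl trans to CHO)
Conditions: (S)-o-tolyl-diphenylprolinol oxazaborolidine (20 mol %), Tf2NH (18 mol %), CH2Cl2, −78 to −40 °C
Reagents that add atoms: none
Why: The N-protonated oxazaborolidine binds the s-trans enal 9 (B–O coordination plus formyl C–H···O contact) and the (E)-silyloxydiene 5 adds in a concerted, asynchronous, suprafacial [4+2] cycloaddition that forms C2–C3 and C5–C4 together; the closest precedent is the oxazaborolidinium-catalysed enantioselective Diels–Alder reaction of 2-substituted acroleins with silyloxy- and alkyl-substituted butadienes. The cyclohexene, the only ring of the target, is closed by this intermolecular cycloaddition and not by cyclisation of a tethered chain. C3 and C4 take their relative configuration from the E geometry of 9 (Cl cis to CH3, trans to CHO), C5 takes its configuration relative to C4 from the endo orientation of the formyl group toward the (E)-dienol ether (OTBS cis to CHO, the future cis C5–O/C4–O pair), and the absolute configuration of all three comes from the catalyst, which shields one face of the bound enal. Regioselectivity is needed and is secured twice by the substrate: the 1-silyloxy group and the 3-alkyl branch both place the largest HOMO coefficient on C2, which bonds to the β-carbon C3 of the enal. Endo selectivity should be favoured because the diene is acyclic (no bridge to clash with the α-methyl group), and the cycloaddition must outrun conjugate addition–chloride elimination at the β-chloro enal, which low temperature and the concerted path favour. The stereocentre-free pair 5/9 thus delivers the ring, the C–Cl bond, the quaternary C4 and the C5–O stereocentre in one operation.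

Step 7
Reactants: 10 cyclohexene carbaldehyde (3R,4S,5R)
Product: 12 diol (1R,3R,4R,5S,6S): C1 CH2CH2OTBS, C3 Cl, C4 CH3 and CH2OH, C5 OTBS, C6 OH trans to the C5 oxygen, via bis-borane 11 (not isolated)
Conditions: BH3·THF (3 equiv), THF, 0 °C to rt; then NaBO3·4H2O, THF/H2O, rt
Reagents that add atoms: sodium perborate, [Na+].[Na+].O[B-]1(O)OO[B-](O)(O)OO1
Why: BH3 reduces the aldehyde and hydroborates the trisubstituted alkene in the anti-Markovnikov sense (B on C6) by syn addition from the face opposite the allylic C5 silyloxy group and the C4 CH2O–boron arm, which sets C1 (arm cis to the C5 oxygen), and perborate replaces B by OH with retention (hydroboration–oxidation).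

Step 8
Reactants: 12 diol (1R,3R,4R,5S,6S)
Product: 13 keto aldehyde (1R,3R,4S,5S): C6 ketone, C4 CHO
Conditions: Dess–Martin periodinane (3 equiv), NaHCO3, CH2Cl2, 0 °C to rt
Reagents that add atoms: none
Why: Dess–Martin oxidation converts both alcohols under buffered, non-epimerising conditions, so the equatorial C1 arm set in step 7 is kept and the transient C6 carbinol centre is erased on purpose.

Step 9
Reactants: 13 keto aldehyde (1R,3R,4S,5S)
Product: 14 keto formate (1R,3R,4R,5S): C4 O–CHO
Conditions: mCPBA (1.5 equiv), NaHCO3, CH2Cl2, 0 °C to rt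
Reagents that add atoms: 3-chloroperbenzoic acid, OOC(=O)c1cccc(Cl)c1
Why: Baeyer–Villiger oxidation of the α-quaternary aldehyde proceeds by migration of the tertiary carbon C4 with retention, turning C4–CHO into C4–OCHO, and the aldehyde should react much faster with the peracid than the hindered cyclohexanone.

Step 10
Reactants: 14 keto formate (1R,3R,4R,5S)
Product: 15 diol (1R,3R,4R,5R,6R): C4 OH (tertiary), C6 OH cis to the C1 arm and the C5 oxygen
Conditions: LiBH(s-Bu)3 (L-Selectride, 4 equiv), THF, −78 °C; AcOH quench at −78 °C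
Reagents that add atoms: none
Why: The bulky hydride attacks the C6 ketone from the equatorial direction (the axial path is blocked by the axial C4 oxygen), giving the axial C6 alcohol cis to the C1 arm and the C5 oxygen, and excess hydride cleaves the formate to the tertiary C4 alcohol (Selectride reduction); the cold quench keeps the alkoxide from displacing the anti chloride.

Step 11
Reactants: 15 diol (1R,3R,4R,5R,6R)
Product: 16 C6 acetate (1R,3R,4R,5R,6R)
Conditions: Ac2O, pyridine, DMAP (cat.), CH2Cl2, rt
Reagents that add atoms: acetic anhydride, CC(=O)OC(C)=O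
Why: DMAP-catalysed acetylation takes place at the secondary C6 hydroxyl while the tertiary C4 hydroxyl should not react under these conditions.

Step 12
Reactants: 16 C6 acetate
Product: 17 primary alcohol (1R,3R,4R,5R,6R): C1 CH2CH2OH, C5 OTBS retained
Conditions: camphorsulfonic acid (0.1 equiv), MeOH/CH2Cl2, 0 °C
Reagents that add atoms: none
Why: Acid-catalysed methanolysis removes the primary silyl ether much faster than the hindered secondary one on C5 (selective desilylation).

Step 13
Reactants: 17 primary alcohol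
Product: 18 aldehyde (1R,3R,4R,5R,6R): C1 CH2CHO
Conditions: Dess–Martin periodinane, NaHCO3, CH2Cl2, rt
Reagents that add atoms: none
Why: Dess–Martin oxidation of the primary alcohol gives the aldehyde without affecting the acetate, the tertiary alcohol or the chloride.

Step 14
Reactants: 18 aldehyde
Product: 20 2-substituted acrolein (1S,3R,4R,5R,6R): C1 C(=CH2)CHO, via Mannich base 19 (not isolated)
Conditions: [Me2N=CH2]I (Eschenmoser's salt), Et3N, CH2Cl2, rt
Reagents that add atoms: dimethyl(methylidene)ammonium iodide, C=[N+](C)C.[I-]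
Why: Mannich reaction of the aldehyde followed by amine-induced β-elimination of dimethylamine (α-methylenation) installs the C7 methylene group.

Step 15
Reactants: 20 2-substituted acrolein
Product: 22 homoallylic alcohol (1S,3R,4R,5R,6R,8S), via borate ester 21 (not isolated)
Conditions: allylB(pin), (S)-TRIP phosphoric acid (5 mol %), toluene, −30 °C; aqueous work-up
Reagents that add atoms: allylboronic acid pinacol ester, C=CCB1OC(C)(C)C(C)(C)O1
Why: Chiral phosphoric acid-catalysed allylboration proceeds through a closed chair transition state in which the catalyst activates the boronate and selects the aldehyde face, so C8 should be set by catalyst control as the S carbinol.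

Step 16
Reactants: 22 homoallylic alcohol
Product: 23 C5,C8-diol (1S,3R,4R,5R,6R,8S)
Conditions: HF·pyridine, THF, 0 °C to rt
Reagents that add atoms: none
Why: Fluoride-mediated desilylation under buffered acidic conditions frees the hindered C5 hydroxyl without acyl migration or epoxide formation from the chlorohydrin.

Step 17
Reactants: 23 C5,C8-diol; 24 angelic acid, (Z)-2-methylbut-2-enoic acid
Product: 26 bis-angelate (1S,3R,4R,5R,6R,8S), via mixed anhydride 25 (not isolated)
Conditions: 24 (6 equiv), 2,4,6-trichlorobenzoyl chloride, Et3N, toluene, rt; then 23, 80 °C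
Reagents that add atoms: none
Why: Yamaguchi esterification through the mixed anhydride acylates both secondary hydroxyls (C5 and C8) and, run without DMAP, should keep the Z geometry of the angelate; the tertiary C4 hydroxyl stays free.

Step 18
Reactants: 26 bis-angelate
Product: 27 prenyl-type alkene (1S,3R,4R,5R,6R,8S): C9H2–C10H=C11(CH3)2
Conditions: 2-methyl-2-butene (excess), second-generation Hoveyda–Grubbs catalyst (H2IMes)Cl2Ru=CH(C6H4-2-O-i-Pr) (5 mol %), CH2Cl2, 40 °C
Reagents that add atoms: 2-methyl-2-butene, CC=C(C)C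
Why: Olefin cross-metathesis with excess 2-methyl-2-butene should convert only the monosubstituted alkene into the trisubstituted alkene, because the 1,1-disubstituted C7 methylene and the angelate double bonds are unreactive toward the ruthenium carbene.

Step 19
Reactants: 27 prenyl-type alkene
Product: 29 CNP0212201.1 (1S,3R,4R,5R,6R,8S,10S), via osmate ester 28 (not isolated)
Conditions: OsO4 (1.05 equiv), (DHQ)2PHAL (1.1 equiv), CH2Cl2, −78 °C; then aq. NaHSO3, THF, rt
Reagents that add atoms: osmium tetroxide, O=[Os](=O)(=O)=O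
Why: Ligand-accelerated osmylation (stoichiometric Sharpless-type asymmetric dihydroxylation) should attack the most electron-rich, trisubstituted C10=C11 alkene from the face dictated by the dihydroquinine ligand to give the 10S diol by syn addition, and neutral reductive hydrolysis of the osmate ester spares the esters and the chlorohydrin.

**Compound list**
1 | 4-(tert-butyldimethylsilyloxy)but-1-yne | C#CCCO[Si](C)(C)C(C)(C)C | starting material
2 | dimethyl[(E)-4-(tert-butyldimethylsilyloxy)-2-methylbut-1-enyl]aluminium | C/C(CCO[Si](C)(C)C(C)(C)C)=C\[Al](C)C | intermediate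
3 | (E)-5-(tert-butyldimethylsilyloxy)-3-methylpent-2-en-1-ol | C/C(CCO[Si](C)(C)C(C)(C)C)=C\CO | intermediate
4 | (E)-5-(tert-butyldimethylsilyloxy)-3-methylpent-2-enal | C/C(CCO[Si](C)(C)C(C)(C)C)=C\C=O | intermediate
5 | (E)-1-(tert-butyldimethylsilyloxy)-3-[2-(tert-butyldimethylsilyloxy)ethyl]buta-1,3-diene | C=C(CCO[Si](C)(C)C(C)(C)C)/C=C/O[Si](C)(C)C(C)(C)C | intermediate
6 | prop-2-yn-1-ol | C#CCO | starting material
7 | (E)-alkenylalane from 6: dimethylaluminium alkoxide with AlMe2 on the terminal alkene carbon, cis to CH3 | C/C(CO[Al](C)C)=C\[Al](C)C | intermediate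
8 | (E)-3-chloro-2-methylprop-2-en-1-ol | C/C(CO)=C\Cl | intermediate
9 | (E)-3-chloro-2-methylprop-2-enal | C/C(C=O)=C\Cl | intermediate
10 | (1S,2R,6R)-2-(tert-butyldimethylsilyloxy)-4-[2-(tert-butyldimethylsilyloxy)ethyl]-6-chloro-1-methylcyclohex-3-ene-1-carbaldehyde (target numbering 3R,4S,5R) | CC(C)(C)[Si](C)(C)OCCC=1C[C@@H](Cl)[C@](C)(C=O)[C@H](O[Si](C)(C)C(C)(C)C)C=1 | intermediate
11 | bis-borane: BH2 on C6 (trans to the C5 oxygen) and CH2O–BH2 on C4; other centres as in 12 | CC(C)(C)[Si](C)(C)OCC[C@@H]1C[C@@H](Cl)[C@](C)(COB)[C@H](O[Si](C)(C)C(C)(C)C)[C@H]1B | intermediate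
12 | diol (1R,3R,4R,5S,6S): C1 CH2CH2OTBS, C3 Cl, C4 CH3/CH2OH, C5 OTBS, C6 OH (trans to C5–O) | CC(C)(C)[Si](C)(C)OCC[C@@H]1C[C@@H](Cl)[C@](C)(CO)[C@H](O[Si](C)(C)C(C)(C)C)[C@H]1O | intermediate
13 | keto aldehyde (1R,3R,4S,5S): C6 ketone, C4 CH3/CHO | CC(C)(C)[Si](C)(C)OCC[C@@H]1C[C@@H](Cl)[C@](C)(C=O)[C@H](O[Si](C)(C)C(C)(C)C)C1=O | intermediate
14 | keto formate (1R,3R,4R,5S): C6 ketone, C4 CH3/OCHO | CC(C)(C)[Si](C)(C)OCC[C@@H]1C[C@@H](Cl)[C@](C)(OC=O)[C@H](O[Si](C)(C)C(C)(C)C)C1=O | intermediate
15 | diol (1R,3R,4R,5R,6R): C4 OH, C6 OH (cis to C1 arm and C5–O) | CC(C)(C)[Si](C)(C)OCC[C@@H]1C[C@@H](Cl)[C@](C)(O)[C@H](O[Si](C)(C)C(C)(C)C)[C@@H]1O | intermediate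
16 | C6 acetate of 15 (1R,3R,4R,5R,6R) | CC(C)(C)[Si](C)(C)OCC[C@@H]1C[C@@H](Cl)[C@](C)(O)[C@H](O[Si](C)(C)C(C)(C)C)[C@@H]1OC(C)=O | intermediate
17 | primary alcohol (1R,3R,4R,5R,6R): C1 CH2CH2OH | OCC[C@@H]1C[C@@H](Cl)[C@](C)(O)[C@H](O[Si](C)(C)C(C)(C)C)[C@@H]1OC(C)=O | intermediate
18 | aldehyde (1R,3R,4R,5R,6R): C1 CH2CHO | O=CC[C@@H]1C[C@@H](Cl)[C@](C)(O)[C@H](O[Si](C)(C)C(C)(C)C)[C@@H]1OC(C)=O | intermediate
19 | Mannich base: C1 CH(CHO)CH2NMe2 (C7 unspecified), ring as in 18 | CN(C)CC(C=O)[C@@H]1C[C@@H](Cl)[C@](C)(O)[C@H](O[Si](C)(C)C(C)(C)C)[C@@H]1OC(C)=O | intermediate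
20 | 2-substituted acrolein (1S,3R,4R,5R,6R): C1 C(=CH2)CHO | C=C(C=O)[C@@H]1C[C@@H](Cl)[C@](C)(O)[C@H](O[Si](C)(C)C(C)(C)C)[C@@H]1OC(C)=O | intermediate
21 | pinacol borate ester of 22 at O8 | C=C([C@H](CC=C)OB2OC(C)(C)C(C)(C)O2)[C@@H]1C[C@@H](Cl)[C@](C)(O)[C@H](O[Si](C)(C)C(C)(C)C)[C@@H]1OC(C)=O | intermediate
22 | homoallylic alcohol (1S,3R,4R,5R,6R,8S): C8 OH, C9H2–CH=CH2 | C=C([C@H](CC=C)O)[C@@H]1C[C@@H](Cl)[C@](C)(O)[C@H](O[Si](C)(C)C(C)(C)C)[C@@H]1OC(C)=O | intermediate
23 | C5,C8-diol (1S,3R,4R,5R,6R,8S) | C=C([C@H](CC=C)O)[C@@H]1C[C@@H](Cl)[C@](C)(O)[C@H](O)[C@@H]1OC(C)=O | intermediate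
24 | angelic acid, (Z)-2-methylbut-2-enoic acid | C/C=C(/C)C(=O)O | starting material
25 | angelic 2,4,6-trichlorobenzoic mixed anhydride | C/C=C(/C)C(=O)OC(=O)c1c(Cl)cc(Cl)cc1Cl | intermediate
26 | C5,C8-bis-angelate (1S,3R,4R,5R,6R,8S) with terminal allyl group | C=C([C@H](CC=C)OC(=O)/C(C)=C\C)[C@@H]1C[C@@H](Cl)[C@](C)(O)[C@H](OC(=O)/C(C)=C\C)[C@@H]1OC(C)=O | intermediate
27 | bis-angelate with C10=C11(CH3)2 alkene (1S,3R,4R,5R,6R,8S) | C=C([C@H](CC=C(C)C)OC(=O)/C(C)=C\C)[C@@H]1C[C@@H](Cl)[C@](C)(O)[C@H](OC(=O)/C(C)=C\C)[C@@H]1OC(C)=O | intermediate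
28 | cyclic osmate ester of the (10S)-C10/C11 glycol (ligand not drawn) | C=C([C@H](C[C@@H]2O[Os](=O)(=O)OC2(C)C)OC(=O)/C(C)=C\C)[C@@H]1C[C@@H](Cl)[C@](C)(O)[C@H](OC(=O)/C(C)=C\C)[C@@H]1OC(C)=O | intermediate
29 | CNP0212201.1 (1S,3R,4R,5R,6R,8S,10S in the numbering above) | C=C([C@H](C[C@H](O)C(C)(C)O)OC(=O)/C(C)=C\C)[C@@H]1C[C@@H](Cl)[C@](C)(O)[C@H](OC(=O)/C(C)=C\C)[C@@H]1OC(C)=O | target

**Count and risks**
Total: 19 steps. Longest linear sequence: 17 steps (steps 1–3 and 6–19); steps 4–5 make the dienophile.

Most likely to fail: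

1. Step 6 (key cycloaddition). What may go wrong: low facial selectivity of the catalyst-bound trisubstituted enal, or protodesilylation of the dienol ether by the strongly acidic catalyst before cycloaddition. Fallback, setting out from 5 and 9 and returning at 12: an uncatalysed thermal cycloaddition (toluene, 80 °C, BHT) should give the racemic endo adduct F1. NaBH4 reduces it to the racemic primary alcohol F2. Acylation with (S)-O-methylmandelic acid (DCC, DMAP) gives two diastereomeric esters, from which the (S)-O-methylmandelate of the (3R,4R,5R) alcohol F3 is separated by chromatography. i-Bu2AlH at −78 °C releases the enantiopure alcohol F4, and BH3·THF then NaBO3·4H2O as in step 7 gives 12. This replaces catalytic asymmetric induction by resolution.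

2. Step 9 (Baeyer–Villiger). What may go wrong: oxygen insertion at the C6 ketone (ring expansion, helped by the α-silyloxy carbon) competing with the aldehyde. Fallback, setting out from 12 and returning at 14: chemoselective oxidation of only the primary alcohol (TEMPO cat., PhI(OAc)2, CH2Cl2) gives the hydroxy aldehyde F5 with the C6 carbinol intact. mCPBA/NaHCO3 then meets a single carbonyl group and gives the hydroxy formate F6, and Dess–Martin oxidation of the C6 alcohol gives 14.

3. Step 19 (osmylation). What may go wrong: attack at the C7 methylene or an angelate alkene, low face selectivity at C10, or acyl migration during osmate hydrolysis. Fallback, setting out from 20 and returning at 29, builds C8–C11 by aldol chemistry instead of allylation/metathesis/osmylation: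
   - 3-Hydroxy-3-methylbutan-2-one is silylated (TESCl, imidazole) to 3-methyl-3-(triethylsilyloxy)butan-2-one F7.
   - Its enol borinate (Ipc2BCl, whichever enantiomer leads to the 8S series; Et3N, Et2O) adds to 20 (reagent-controlled methyl ketone aldol) to give the (8S)-β-hydroxy ketone F8.
   - Me4NBH(OAc)3 in MeCN/AcOH (hydroxyl-directed anti reduction) gives the 8,10-anti diol F9.
   - 2,2-Dimethoxypropane/PPTS in acetone removes the tertiary silyl ether and ties O10/O11 into the dioxolane F10; the anti 1,3-diol disfavours the six-membered acetonide, so O8 should stay free.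
   - HF·pyridine gives the C5,C8-diol F11, and acylation as in step 17 gives the bis-angelate acetonide F12.
   - 80 % aqueous AcOH at 40 °C releases 29.

Further compounds
F1 | step 6 | racemic endo adduct, racemate of 10 (one enantiomer drawn) | CC(C)(C)[Si](C)(C)OCCC=1C[C@@H](Cl)[C@](C)(C=O)[C@H](O[Si](C)(C)C(C)(C)C)C=1
F2 | step 6 | racemic primary alcohol from F1, C4 CH3/CH2OH (one enantiomer drawn) | CC(C)(C)[Si](C)(C)OCCC=1C[C@@H](Cl)[C@](C)(CO)[C@H](O[Si](C)(C)C(C)(C)C)C=1
F3 | step 6 | (S)-O-methylmandelate of the (3R,4R,5R) alcohol | CC(C)(C)[Si](C)(C)OCCC=1C[C@@H](Cl)[C@](C)(COC(=O)[C@@H](OC)c2ccccc2)[C@H](O[Si](C)(C)C(C)(C)C)C=1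
F4 | step 6 | enantiopure (3R,4R,5R) primary alcohol | CC(C)(C)[Si](C)(C)OCCC=1C[C@@H](Cl)[C@](C)(CO)[C@H](O[Si](C)(C)C(C)(C)C)C=1
F5 | step 9 | hydroxy aldehyde (1R,3R,4S,5S,6S): C4 CHO, C6 OH | CC(C)(C)[Si](C)(C)OCC[C@@H]1C[C@@H](Cl)[C@](C)(C=O)[C@H](O[Si](C)(C)C(C)(C)C)[C@H]1O
F6 | step 9 | hydroxy formate (1R,3R,4R,5R,6S): C4 OCHO, C6 OH | CC(C)(C)[Si](C)(C)OCC[C@@H]1C[C@@H](Cl)[C@](C)(OC=O)[C@H](O[Si](C)(C)C(C)(C)C)[C@H]1O
F7 | step 19 | 3-methyl-3-(triethylsilyloxy)butan-2-one | CC(=O)C(C)(C)O[Si](CC)(CC)CC
F8 | step 19 | (8S)-β-hydroxy ketone: C8 OH, C10 ketone, C11 OTES | C=C([C@H](CC(=O)C(C)(C)O[Si](CC)(CC)CC)O)[C@@H]1C[C@@H](Cl)[C@](C)(O)[C@H](O[Si](C)(C)C(C)(C)C)[C@@H]1OC(C)=O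
F9 | step 19 | (8S,10S)-anti diol, C11 OTES | C=C([C@H](C[C@H](O)C(C)(C)O[Si](CC)(CC)CC)O)[C@@H]1C[C@@H](Cl)[C@](C)(O)[C@H](O[Si](C)(C)C(C)(C)C)[C@@H]1OC(C)=O
F10 | step 19 | C10/C11 acetonide, C8 OH free, C5 OTBS | C=C([C@H](C[C@@H]2OC(C)(C)OC2(C)C)O)[C@@H]1C[C@@H](Cl)[C@](C)(O)[C@H](O[Si](C)(C)C(C)(C)C)[C@@H]1OC(C)=O
F11 | step 19 | C10/C11 acetonide, C5 and C8 OH free | C=C([C@H](C[C@@H]2OC(C)(C)OC2(C)C)O)[C@@H]1C[C@@H](Cl)[C@](C)(O)[C@H](O)[C@@H]1OC(C)=O
F12 | step 19 | C5,C8-bis-angelate C10/C11 acetonide | C=C([C@H](C[C@@H]2OC(C)(C)OC2(C)C)OC(=O)/C(C)=C\C)[C@@H]1C[C@@H](Cl)[C@](C)(O)[C@H](OC(=O)/C(C)=C\C)[C@@H]1OC(C)=O
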